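Nakijiquinone E is cut at the N–quinone bond into hydroxymethoxyquinone 20 and aminoresorcylate 36; both sesquiterpene units grow from (S)-3,4-dimethylcyclohex-2-enone by benzylic conjugate addition, pentynyl alkylation and methylenation. Everything rests on closing ring A (C1–C5, C10) of the methylidene-decalin unit last. A Pd2(dba)3/AcOH/Et3SiH reductive cyclization of a 1,7-enyne forms the C4–C5 bond, converts the alkyne into the C4 exocyclic methylene and the ring-B methylidene carbon into the C5 methyl group, and so sets the quaternary C5 and the trans ring fusion in one operation. It exploits the adjacent C4(=CH2)/C5(CH3) pair. The precursor is a monocyclic methylidenecyclohexane carrying a pent-4-ynyl chain at C10.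

Key step: step 20

Remark on the chemistry: sesquiterpene carbons carry avarane locants (ring A = C1–C5 and C10, ring B = C5–C10); C10 of ketones 15 and 29 is epimerisable and its all-equatorial epimer is assumed to be the thermodynamic one, by a modest margin.

Step 1
Reactants: 1 propanal; 2 but-3-en-2-one
Product: 3 (S)-2-methyl-5-oxohexanal
Conditions: (R)-2-[methoxy(diphenyl)methyl]pyrrolidine (5 mol %), ethyl 3,4-dihydroxybenzoate (20 mol %), neat, 4 °C
Reagents that add atoms: none
Why: Enamine-catalysed asymmetric Michael addition in which the diarylprolinol ether shields one face of the E-enamine of propanal, so that the enone should add to give the (S)-configured methyl-bearing centre (the future C8 of both terpene units).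

Step 2
Reactants: 3 (S)-2-methyl-5-oxohexanal
Product: 4 (S)-4-methylcyclohex-2-en-1-one
Conditions: LiOH (0.1 equiv), i-PrOH, rt
Reagents that add atoms: none
Why: Intramolecular aldol condensation of the methyl ketone onto the aldehyde closes ring B, and the stereocentre becomes the configurationally stable γ-position of the enone.

Step 3
Reactants: 4 (S)-4-methylcyclohex-2-en-1-one
Product: 5 trimethyl{[(3R,4S)-3,4-dimethylcyclohex-1-en-1-yl]oxy}silane
Conditions: MeMgBr, CuBr·SMe2 (5 mol %), TMSCl, HMPA, THF, −78 °C; Et3N/pentane work-up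
Reagents that add atoms: methylmagnesium bromide C[Mg]Br; chlorotrimethylsilane C[Si](C)(C)Cl
Why: CuBr·SMe2-catalysed, chlorosilane-accelerated conjugate addition anti to the C4 methyl group with in situ O-silylation; the new C3 centre is transient because it becomes sp2 again in step 4.

Step 4
Reactants: 5 trimethyl{[(3R,4S)-3,4-dimethylcyclohex-1-en-1-yl]oxy}silane
Product: 6 (S)-3,4-dimethylcyclohex-2-en-1-one
Conditions: Pd(OAc)2 (10 mol %), O2 (1 atm), DMSO, rt
Reagents that add atoms: none
Why: Saegusa–Ito oxidation (palladium enolate, β-hydride elimination toward the methyl-bearing carbon) restores the enone, now β-methylated, without touching the C4 stereocentre.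

Step 5
Reactants: 7 1,2,4,5-tetramethoxybenzene
Product: 9 (2,3,5,6-tetramethoxyphenyl)methanol, via aryllithium 8 (not isolated)
Conditions: n-BuLi, TMEDA, THF, 0 °C; (CH2O)n, −78 °C → rt; H2O
Reagents that add atoms: formaldehyde (from paraformaldehyde) C=O
Why: Directed ortho-lithiation at the position flanked by two methoxy groups, then hydroxymethylation of the aryllithium.

Step 6
Reactants: 9 (2,3,5,6-tetramethoxyphenyl)methanol
Product: 10 3-(chloromethyl)-1,2,4,5-tetramethoxybenzene
Conditions: conc. aq. HCl, CH2Cl2, 0 °C → rt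
Reagents that add atoms: hydrogen chloride Cl
Why: SN1-type substitution of an electron-rich benzylic alcohol by chloride.

Step 7
Reactants: 10 3-(chloromethyl)-1,2,4,5-tetramethoxybenzene; 6 (S)-3,4-dimethylcyclohex-2-en-1-one
Product: 12 trimethyl({(3R,4S)-3,4-dimethyl-3-[(2,3,5,6-tetramethoxyphenyl)methyl]cyclohex-1-en-1-yl}oxy)silane, via benzylmagnesium chloride 11 (not isolated)
Conditions: Mg, THF, 0 °C (slow addition); then 6, CuBr·SMe2 (10 mol %), TMSCl, HMPA, THF, −78 → −40 °C; Et3N/pentane work-up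
Reagents that add atoms: chlorotrimethylsilane C[Si](C)(C)Cl
Why: CuBr·SMe2-catalysed, TMSCl/HMPA-accelerated 1,4-addition of the benzylic Grignard reagent anti to the pseudoaxial C8 methyl group sets the quaternary C9 (arylmethyl trans, methyl cis to the C8 methyl), and the enolate is trapped regiospecifically as the C5–C10 enol silane.

Step 8
Reactants: 12 trimethyl({(3R,4S)-3,4-dimethyl-3-[(2,3,5,6-tetramethoxyphenyl)methyl]cyclohex-1-en-1-yl}oxy)silane; 13 5-iodopent-1-yne
Product: 15 (2S,3R,4S)-3,4-dimethyl-2-(pent-4-yn-1-yl)-3-[(2,3,5,6-tetramethoxyphenyl)methyl]cyclohexan-1-one, via lithium enolate 14 (not isolated)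
Conditions: MeLi (1.0 equiv), THF, 0 °C; 13, HMPA, −78 °C → rt; then NaOMe (cat.), MeOH, rt
Reagents that add atoms: none
Why: Regiospecific lithium enolate formation from the enol silane and SN2 alkylation at C10, followed by base equilibration of this epimerisable centre toward the all-equatorial ketone (pentynyl chain cis to the C8 and C9 methyl groups, trans to the arylmethyl group); the minor C10 epimer would be separated and re-equilibrated.

Step 9
Reactants: 15 (2S,3R,4S)-3,4-dimethyl-2-(pent-4-yn-1-yl)-3-[(2,3,5,6-tetramethoxyphenyl)methyl]cyclohexan-1-one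
Product: 16 3-{[(1R,2R,6S)-1,6-dimethyl-3-methylidene-2-(pent-4-yn-1-yl)cyclohexyl]methyl}-1,2,4,5-tetramethoxybenzene
Conditions: Ph3PCH3Br, KOt-Bu (excess ylide), toluene, rt → 80 °C
Reagents that add atoms: methyltriphenylphosphonium bromide C[P+](c1ccccc1)(c1ccccc1)c1ccccc1.[Br-]
Why: Wittig methylenation turns C5=O into the exocyclic C5=CH2 without affecting the terminal alkyne or the stereocentres.

Step 10
Reactants: 16 3-{[(1R,2R,6S)-1,6-dimethyl-3-methylidene-2-(pent-4-yn-1-yl)cyclohexyl]methyl}-1,2,4,5-tetramethoxybenzene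
Product: 17 3-{[(1R,2S,4aS,8aS)-1,2,4a-trimethyl-5-methylidenedecahydronaphthalen-1-yl]methyl}-1,2,4,5-tetramethoxybenzene
Conditions: Pd2(dba)3·CHCl3 (2.5 mol %), P(o-tol)3 (10 mol %), AcOH, Et3SiH, toluene, rt → 50 °C
Reagents that add atoms: none
Why: Palladium-catalysed reductive cyclization of the 1,7-enyne (hydropalladation, 6-exo-trig carbopalladation, silane reduction), run here first on the quinone-half precursor; the axial C9 methyl directs C4 to the α face of C5, which should give the trans-decalin with the new C5 methyl.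

Step 11
Reactants: 17 3-{[(1R,2S,4aS,8aS)-1,2,4a-trimethyl-5-methylidenedecahydronaphthalen-1-yl]methyl}-1,2,4,5-tetramethoxybenzene
Product: 18 3-{[(1R,2S,4aS,8aS)-1,2,4a,5-tetramethyl-1,2,3,4,4a,7,8,8a-octahydronaphthalen-1-yl]methyl}-1,2,4,5-tetramethoxybenzene
Conditions: RhCl3·3H2O (20 mol %), EtOH, reflux
Reagents that add atoms: none
Why: RhCl3-mediated alkene isomerisation moves the exocyclic double bond into the only available endocyclic position (C3=C4), the more stable trisubstituted alkene, with no stereocentre affected.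

Step 12
Reactants: 18 3-{[(1R,2S,4aS,8aS)-1,2,4a,5-tetramethyl-1,2,3,4,4a,7,8,8a-octahydronaphthalen-1-yl]methyl}-1,2,4,5-tetramethoxybenzene
Product: 19 2,5-dimethoxy-3-{[(1R,2S,4aS,8aS)-1,2,4a,5-tetramethyl-1,2,3,4,4a,7,8,8a-octahydronaphthalen-1-yl]methyl}cyclohexa-2,5-diene-1,4-dione
Conditions: (NH4)2Ce(NO3)6 (2.5 equiv), MeCN/H2O, 0 °C
Reagents that add atoms: water O
Why: Oxidative demethylation of the electron-rich tetramethoxyarene to the para-quinone; both para pairings of methoxy groups lead to the same 3-alkyl-2,5-dimethoxyquinone.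

Step 13
Reactants: 19 2,5-dimethoxy-3-{[(1R,2S,4aS,8aS)-1,2,4a,5-tetramethyl-1,2,3,4,4a,7,8,8a-octahydronaphthalen-1-yl]methyl}cyclohexa-2,5-diene-1,4-dione
Product: 20 2-hydroxy-5-methoxy-3-{[(1R,2S,4aS,8aS)-1,2,4a,5-tetramethyl-1,2,3,4,4a,7,8,8a-octahydronaphthalen-1-yl]methyl}cyclohexa-2,5-diene-1,4-dione (isospongiaquinone)
Conditions: KOH, MeOH/H2O, rt; then 1 M HCl
Reagents that add atoms: potassium hydroxide [K+].[OH-]
Why: Regioselective saponification of a vinylogous ester by addition–elimination; the methoxy group next to the bulky alkyl substituent is twisted out of conjugation and is the one expected to be displaced, as is typical of 3-alkyl-2,5-dimethoxybenzoquinones.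

Step 14
Reactants: 21 2,4-dihydroxybenzaldehyde
Product: 22 2,4-bis(methoxymethoxy)benzaldehyde
Conditions: NaH, MOMCl, DMF, 0 °C → rt
Reagents that add atoms: chloromethyl methyl ether COCCl
Why: Williamson-type O-alkylation of both phenoxides gives acetal protecting groups that tolerate the organometallic steps.

Step 15
Reactants: 22 2,4-bis(methoxymethoxy)benzaldehyde
Product: 23 [2,4-bis(methoxymethoxy)phenyl]methanol
Conditions: NaBH4, MeOH, 0 °C
Reagents that add atoms: none
Why: Hydride reduction of the aldehyde.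

Step 16
Reactants: 23 [2,4-bis(methoxymethoxy)phenyl]methanol
Product: 25 1-(chloromethyl)-2,4-bis(methoxymethoxy)benzene, via benzylic mesylate 24 (not isolated)
Conditions: MsCl, i-Pr2NEt, CH2Cl2, 0 °C → rt; used at once
Reagents that add atoms: methanesulfonyl chloride CS(=O)(=O)Cl
Why: Mesylation of the electron-rich benzylic alcohol and in situ displacement by chloride under non-acidic conditions that spare the MOM ethers.

Step 17
Reactants: 25 1-(chloromethyl)-2,4-bis(methoxymethoxy)benzene; 6 (S)-3,4-dimethylcyclohex-2-en-1-one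
Product: 27 ({(3R,4S)-3-{[2,4-bis(methoxymethoxy)phenyl]methyl}-3,4-dimethylcyclohex-1-en-1-yl}oxy)trimethylsilane, via benzylmagnesium chloride 26 (not isolated)
Conditions: Mg, THF, 0 °C (slow addition); then 6, CuBr·SMe2 (10 mol %), TMSCl, HMPA, THF, −78 → −40 °C; Et3N/pentane work-up
Reagents that add atoms: chlorotrimethylsilane C[Si](C)(C)Cl
Why: CuBr·SMe2-catalysed, TMSCl/HMPA-accelerated conjugate addition of the benzylic Grignard reagent anti to the pseudoaxial C8 methyl group sets the quaternary C9, and silylation fixes the C5–C10 enolate regiochemistry.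

Step 18
Reactants: 27 ({(3R,4S)-3-{[2,4-bis(methoxymethoxy)phenyl]methyl}-3,4-dimethylcyclohex-1-en-1-yl}oxy)trimethylsilane; 13 5-iodopent-1-yne
Product: 29 (2S,3R,4S)-3-{[2,4-bis(methoxymethoxy)phenyl]methyl}-3,4-dimethyl-2-(pent-4-yn-1-yl)cyclohexan-1-one, via lithium enolate 28 (not isolated)
Conditions: MeLi (1.0 equiv), THF, 0 °C; 13, HMPA, −78 °C → rt; then NaOMe (cat.), MeOH, rt
Reagents that add atoms: none
Why: Regiospecific enolate generation and SN2 alkylation at C10, then thermodynamic equilibration of this epimerisable centre toward the all-equatorial isomer with the chain cis to the C8 and C9 methyl groups; the minor epimer would be recycled.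

Step 19
Reactants: 29 (2S,3R,4S)-3-{[2,4-bis(methoxymethoxy)phenyl]methyl}-3,4-dimethyl-2-(pent-4-yn-1-yl)cyclohexan-1-one
Product: 30 1-{[(1R,2R,6S)-1,6-dimethyl-3-methylidene-2-(pent-4-yn-1-yl)cyclohexyl]methyl}-2,4-bis(methoxymethoxy)benzene
Conditions: Ph3PCH3Br, KOt-Bu (excess ylide), toluene, rt → 80 °C
Reagents that add atoms: methyltriphenylphosphonium bromide C[P+](c1ccccc1)(c1ccccc1)c1ccccc1.[Br-]
Why: Wittig methylenation installs the exocyclic C5=CH2 acceptor of the enyne and removes the only epimerising group next to C10.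

Step 20
Reactants: 30 1-{[(1R,2R,6S)-1,6-dimethyl-3-methylidene-2-(pent-4-yn-1-yl)cyclohexyl]methyl}-2,4-bis(methoxymethoxy)benzene
Product: 31 2,4-bis(methoxymethoxy)-1-{[(1R,2S,4aS,8aS)-1,2,4a-trimethyl-5-methylidenedecahydronaphthalen-1-yl]methyl}benzene
Conditions: Pd2(dba)3·CHCl3 (2.5 mol %), P(o-tol)3 (10 mol %), AcOH (1.5 equiv), Et3SiH (excess), toluene, rt → 50 °C
Reagents that add atoms: none
Why: Zerovalent palladium and acetic acid form H–Pd–OAc, which adds across the terminal alkyne with palladium on the internal carbon C4; this alkenylpalladium inserts the exocyclic C5=CH2 bond of ring B by syn-carbopalladation, and the resulting neopentyl-type alkylpalladium, which has no β-hydrogen, is reduced by triethylsilane so that the former methylidene carbon becomes the C5 methyl group. The closest known reaction type is the palladium-catalysed reductive cyclization of 1,6- and 1,7-enynes under acetic acid/silane conditions, a hydrometalative relative of the reductive Heck reaction. Ring A is closed in the 6-exo-trig mode through a chair-like transition state in which the equatorial C10 tether delivers C4 to C5. The new quaternary stereocentre C5 is controlled by the axial C9 methyl group, which is 1,3 to C5 and shields its β face, so that C4 should bond on the α face trans to the C10–C1 bond and the new methyl should end axial, giving the trans-decalin. The step needs hydropalladation of the alkyne in preference to the 1,1-disubstituted alkene, exo rather than endo insertion, and reduction of the alkylpalladium before it can add to the new alkene; the terminal alkyne, the six-membered chair geometry and the excess silane should secure these, and the 1,1-disubstituted acceptor excludes β-hydride elimination.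

Step 21
Reactants: 31 2,4-bis(methoxymethoxy)-1-{[(1R,2S,4aS,8aS)-1,2,4a-trimethyl-5-methylidenedecahydronaphthalen-1-yl]methyl}benzene
Product: 32 4-{[(1R,2S,4aS,8aS)-1,2,4a-trimethyl-5-methylidenedecahydronaphthalen-1-yl]methyl}benzene-1,3-diol
Conditions: ZnBr2, n-PrSH, CH2Cl2, 0 °C
Reagents that add atoms: none
Why: Lewis acid/thiol transacetalisation removes both aryl MOM ethers under conditions too mild to protonate the exocyclic alkene.

Step 22
Reactants: 32 4-{[(1R,2S,4aS,8aS)-1,2,4a-trimethyl-5-methylidenedecahydronaphthalen-1-yl]methyl}benzene-1,3-diol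
Product: 33 2,4-dihydroxy-5-{[(1R,2S,4aS,8aS)-1,2,4a-trimethyl-5-methylidenedecahydronaphthalen-1-yl]methyl}benzoic acid
Conditions: KHCO3 (excess), CO2 (1 atm), DMF, 120 °C; then 1 M HCl, 0 °C
Reagents that add atoms: carbon dioxide (delivered by KHCO3 under CO2) O=C=O
Why: Kolbe–Schmitt carboxylation of the resorcinol under potassium bicarbonate conditions goes ortho to one hydroxyl and para to the other (β-resorcylic mode), which is the free position meta to the alkyl group.

Step 23
Reactants: 33 2,4-dihydroxy-5-{[(1R,2S,4aS,8aS)-1,2,4a-trimethyl-5-methylidenedecahydronaphthalen-1-yl]methyl}benzoic acid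
Product: 34 methyl 2,4-dihydroxy-5-{[(1R,2S,4aS,8aS)-1,2,4a-trimethyl-5-methylidenedecahydronaphthalen-1-yl]methyl}benzoate
Conditions: MeI (1.1 equiv), NaHCO3, DMF, rt
Reagents that add atoms: iodomethane CI
Why: Chemoselective SN2 O-methylation of the carboxylate, since bicarbonate does not deprotonate the phenols appreciably.

Step 24
Reactants: 34 methyl 2,4-dihydroxy-5-{[(1R,2S,4aS,8aS)-1,2,4a-trimethyl-5-methylidenedecahydronaphthalen-1-yl]methyl}benzoate
Product: 35 methyl 2,4-dihydroxy-3-[(E)-phenyldiazenyl]-5-{[(1R,2S,4aS,8aS)-1,2,4a-trimethyl-5-methylidenedecahydronaphthalen-1-yl]methyl}benzoate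
Conditions: PhN2+ BF4−, pyridine, THF, 0 °C
Reagents that add atoms: benzenediazonium tetrafluoroborate N#[N+]c1ccccc1.F[B-](F)(F)F
Why: Azo coupling (electrophilic aromatic substitution) at the only activated free position, C3 between the two hydroxyl groups, under conditions that leave the alkene alone.

Step 25
Reactants: 35 methyl 2,4-dihydroxy-3-[(E)-phenyldiazenyl]-5-{[(1R,2S,4aS,8aS)-1,2,4a-trimethyl-5-methylidenedecahydronaphthalen-1-yl]methyl}benzoate
Product: 36 methyl 3-amino-2,4-dihydroxy-5-{[(1R,2S,4aS,8aS)-1,2,4a-trimethyl-5-methylidenedecahydronaphthalen-1-yl]methyl}benzoate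
Conditions: Na2S2O4, THF/H2O, 50 °C, Ar; used directly
Reagents that add atoms: none
Why: Dithionite reduction cleaves the N=N bond to the aminoresorcinol without touching alkene or ester.

Step 26
Reactants: 36 methyl 3-amino-2,4-dihydroxy-5-{[(1R,2S,4aS,8aS)-1,2,4a-trimethyl-5-methylidenedecahydronaphthalen-1-yl]methyl}benzoate; 20 isospongiaquinone
Product: 37 nakijiquinone E
Conditions: NaHCO3, EtOH, 40 °C, Ar, dark
Reagents that add atoms: none
Why: Addition–elimination at a vinylogous ester: the arylamine should displace methoxide at the unhindered C5 of the quinone, while the C2 hydroxyl next to the alkyl group stays as an unreactive vinylogous carboxylate; no stereocentre is touched.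

Compound list
1 | propanal | CCC=O | starting material
2 | but-3-en-2-one | CC(=O)C=C | starting material
3 | (S)-2-methyl-5-oxohexanal | O=C[C@@H](C)CCC(C)=O | intermediate
4 | (S)-4-methylcyclohex-2-en-1-one | O=C1C=C[C@@H](C)CC1 | intermediate
5 | trimethyl{[(3R,4S)-3,4-dimethylcyclohex-1-en-1-yl]oxy}silane | C[Si](C)(C)OC1=C[C@H](C)[C@@H](C)CC1 | intermediate
6 | (S)-3,4-dimethylcyclohex-2-en-1-one | O=C1C=C(C)[C@@H](C)CC1 | intermediate
7 | 1,2,4,5-tetramethoxybenzene | COc1cc(OC)c(OC)cc1OC | starting material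
8 | (2,3,5,6-tetramethoxyphenyl)lithium | [Li]c1c(OC)c(OC)cc(OC)c1OC | intermediate
9 | (2,3,5,6-tetramethoxyphenyl)methanol | OCc1c(OC)c(OC)cc(OC)c1OC | intermediate
10 | 3-(chloromethyl)-1,2,4,5-tetramethoxybenzene | ClCc1c(OC)c(OC)cc(OC)c1OC | intermediate
11 | [(2,3,5,6-tetramethoxyphenyl)methyl]magnesium chloride | Cl[Mg]Cc1c(OC)c(OC)cc(OC)c1OC | intermediate
12 | trimethyl({(3R,4S)-3,4-dimethyl-3-[(2,3,5,6-tetramethoxyphenyl)methyl]cyclohex-1-en-1-yl}oxy)silane | C[Si](C)(C)OC1=C[C@](C)(Cc2c(OC)c(OC)cc(OC)c2OC)[C@@H](C)CC1 | intermediate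
13 | 5-iodopent-1-yne | C#CCCCI | starting material
14 | lithium (3R,4S)-3,4-dimethyl-3-[(2,3,5,6-tetramethoxyphenyl)methyl]cyclohex-1-en-1-olate | [Li]OC1=C[C@](C)(Cc2c(OC)c(OC)cc(OC)c2OC)[C@@H](C)CC1 | intermediate
15 | (2S,3R,4S)-3,4-dimethyl-2-(pent-4-yn-1-yl)-3-[(2,3,5,6-tetramethoxyphenyl)methyl]cyclohexan-1-one | C#CCCC[C@H]1[C@](C)(Cc2c(OC)c(OC)cc(OC)c2OC)[C@@H](C)CCC1=O | intermediate
16 | 3-{[(1R,2R,6S)-1,6-dimethyl-3-methylidene-2-(pent-4-yn-1-yl)cyclohexyl]methyl}-1,2,4,5-tetramethoxybenzene | C#CCCC[C@H]1[C@](C)(Cc2c(OC)c(OC)cc(OC)c2OC)[C@@H](C)CCC1=C | intermediate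
17 | 3-{[(1R,2S,4aS,8aS)-1,2,4a-trimethyl-5-methylidenedecahydronaphthalen-1-yl]methyl}-1,2,4,5-tetramethoxybenzene | C=C1CCC[C@H]2[C@](C)(Cc3c(OC)c(OC)cc(OC)c3OC)[C@@H](C)CC[C@]12C | intermediate
18 | 3-{[(1R,2S,4aS,8aS)-1,2,4a,5-tetramethyl-1,2,3,4,4a,7,8,8a-octahydronaphthalen-1-yl]methyl}-1,2,4,5-tetramethoxybenzene | CC1=CCC[C@H]2[C@](C)(Cc3c(OC)c(OC)cc(OC)c3OC)[C@@H](C)CC[C@]12C | intermediate
19 | 2,5-dimethoxy-3-{[(1R,2S,4aS,8aS)-1,2,4a,5-tetramethyl-1,2,3,4,4a,7,8,8a-octahydronaphthalen-1-yl]methyl}cyclohexa-2,5-diene-1,4-dione | CC1=CCC[C@H]2[C@](C)(CC3=C(OC)C(=O)C=C(OC)C3=O)[C@@H](C)CC[C@]12C | intermediate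
20 | 2-hydroxy-5-methoxy-3-{[(1R,2S,4aS,8aS)-1,2,4a,5-tetramethyl-1,2,3,4,4a,7,8,8a-octahydronaphthalen-1-yl]methyl}cyclohexa-2,5-diene-1,4-dione (isospongiaquinone) | CC1=CCC[C@H]2[C@](C)(CC3=C(O)C(=O)C=C(OC)C3=O)[C@@H](C)CC[C@]12C | intermediate
21 | 2,4-dihydroxybenzaldehyde | O=Cc1ccc(O)cc1O | starting material
22 | 2,4-bis(methoxymethoxy)benzaldehyde | O=Cc1ccc(OCOC)cc1OCOC | intermediate
23 | [2,4-bis(methoxymethoxy)phenyl]methanol | OCc1ccc(OCOC)cc1OCOC | intermediate
24 | [2,4-bis(methoxymethoxy)phenyl]methyl methanesulfonate | CS(=O)(=O)OCc1ccc(OCOC)cc1OCOC | intermediate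
25 | 1-(chloromethyl)-2,4-bis(methoxymethoxy)benzene | ClCc1ccc(OCOC)cc1OCOC | intermediate
26 | {[2,4-bis(methoxymethoxy)phenyl]methyl}magnesium chloride | Cl[Mg]Cc1ccc(OCOC)cc1OCOC | intermediate
27 | ({(3R,4S)-3-{[2,4-bis(methoxymethoxy)phenyl]methyl}-3,4-dimethylcyclohex-1-en-1-yl}oxy)trimethylsilane | C[Si](C)(C)OC1=C[C@](C)(Cc2ccc(OCOC)cc2OCOC)[C@@H](C)CC1 | intermediate
28 | lithium (3R,4S)-3-{[2,4-bis(methoxymethoxy)phenyl]methyl}-3,4-dimethylcyclohex-1-en-1-olate | [Li]OC1=C[C@](C)(Cc2ccc(OCOC)cc2OCOC)[C@@H](C)CC1 | intermediate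
29 | (2S,3R,4S)-3-{[2,4-bis(methoxymethoxy)phenyl]methyl}-3,4-dimethyl-2-(pent-4-yn-1-yl)cyclohexan-1-one | C#CCCC[C@H]1[C@](C)(Cc2ccc(OCOC)cc2OCOC)[C@@H](C)CCC1=O | intermediate
30 | 1-{[(1R,2R,6S)-1,6-dimethyl-3-methylidene-2-(pent-4-yn-1-yl)cyclohexyl]methyl}-2,4-bis(methoxymethoxy)benzene | C#CCCC[C@H]1[C@](C)(Cc2ccc(OCOC)cc2OCOC)[C@@H](C)CCC1=C | intermediate
31 | 2,4-bis(methoxymethoxy)-1-{[(1R,2S,4aS,8aS)-1,2,4a-trimethyl-5-methylidenedecahydronaphthalen-1-yl]methyl}benzene | C=C1CCC[C@H]2[C@](C)(Cc3ccc(OCOC)cc3OCOC)[C@@H](C)CC[C@]12C | intermediate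
32 | 4-{[(1R,2S,4aS,8aS)-1,2,4a-trimethyl-5-methylidenedecahydronaphthalen-1-yl]methyl}benzene-1,3-diol | C=C1CCC[C@H]2[C@](C)(Cc3ccc(O)cc3O)[C@@H](C)CC[C@]12C | intermediate
33 | 2,4-dihydroxy-5-{[(1R,2S,4aS,8aS)-1,2,4a-trimethyl-5-methylidenedecahydronaphthalen-1-yl]methyl}benzoic acid | C=C1CCC[C@H]2[C@](C)(Cc3cc(C(=O)O)c(O)cc3O)[C@@H](C)CC[C@]12C | intermediate
34 | methyl 2,4-dihydroxy-5-{[(1R,2S,4aS,8aS)-1,2,4a-trimethyl-5-methylidenedecahydronaphthalen-1-yl]methyl}benzoate | C=C1CCC[C@H]2[C@](C)(Cc3cc(C(=O)OC)c(O)cc3O)[C@@H](C)CC[C@]12C | intermediate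
35 | methyl 2,4-dihydroxy-3-[(E)-phenyldiazenyl]-5-{[(1R,2S,4aS,8aS)-1,2,4a-trimethyl-5-methylidenedecahydronaphthalen-1-yl]methyl}benzoate | C=C1CCC[C@H]2[C@](C)(Cc3cc(C(=O)OC)c(O)c(/N=N/c4ccccc4)c3O)[C@@H](C)CC[C@]12C | intermediate
36 | methyl 3-amino-2,4-dihydroxy-5-{[(1R,2S,4aS,8aS)-1,2,4a-trimethyl-5-methylidenedecahydronaphthalen-1-yl]methyl}benzoate | C=C1CCC[C@H]2[C@](C)(Cc3cc(C(=O)OC)c(O)c(N)c3O)[C@@H](C)CC[C@]12C | intermediate
37 | nakijiquinone E | C=C1CCC[C@H]2[C@](C)(Cc3cc(C(=O)OC)c(O)c(NC4=CC(=O)C(O)=C(C[C@]5(C)[C@@H](C)CC[C@]6(C)C(C)=CCC[C@@H]56)C4=O)c3O)[C@@H](C)CC[C@]12C | target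

Total step count: 26. Longest linear sequence: 14 steps (1–4, then 17–26); the quinone half (5–13) and the benzylic chloride (14–16) are side branches.

Steps most likely to fail

Step 20 (key step). Hydropalladation of the alkyne may lead to simple reduction or oligomerisation faster than insertion into the hindered methylidene group, or H–Pd–OAc may isomerise the exocyclic alkenes; facial selectivity at C5 is predicted, not assured. Step 10 is the same reaction on the tetramethoxy series and is the natural place to test it first. The fallback generates the alkenylpalladium by oxidative addition instead of hydropalladation. Enol silane 27 would be alkylated (MeLi; HMPA; then NaOMe/MeOH) with the known reagent 2-bromo-5-iodopent-1-ene in place of 13 to give bromo ketone F1. Wittig methylenation would give bromo diene F2. A reductive Heck cyclization (Pd(OAc)2, PPh3, HCO2Na, Et4NCl, DMF, 80 °C) would then close ring A and return to 31.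

Step 18 (and its sister step 8). SN2 alkylation of the hindered enolate next to the quaternary C9 may be slow and lose material to proton transfer or O-alkylation. Kinetic attack is likely to occur on the wrong face of C10, so the configuration rests on an equilibration with only a modest bias. The fallback replaces C–C bond formation at C10 by proton delivery to C10. Enol silane 27 would undergo a Mukaiyama aldol reaction with pent-4-ynal (BF3·OEt2, CH2Cl2, −78 °C) to give hydroxy ketone F3. Mesylation and elimination (MsCl, Et3N, 0 °C → rt) would give the exocyclic enone F4. Conjugate reduction with L-Selectride (THF, −78 °C) forms the C5–C10 enolate regiospecifically, and kinetic axial protonation on the α face, anti to the axial C9 methyl, should return ketone 29.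

Step 17 (and its sister step 7). The electron-rich benzylic Grignard reagent may be lost to Wurtz coupling during its formation, or may add 1,2 to the hindered β,β-disubstituted enone. The fallback uses a stabilised benzylic carbanion as the Michael donor. Chloride 25 and PhSO2Na (DMF, rt) would give sulfone F5. Its lithio derivative (n-BuLi, THF/HMPA, −78 °C) should add to enone 6 anti to the C8 methyl; the enolate would be alkylated in situ with 13 and equilibrated to keto sulfone F6. Wittig methylenation would give F7, and reductive desulfonylation (Mg, MeOH, rt) would return to enyne 30.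

Further compounds
F1 | step 20 | (2S,3R,4S)-3-{[2,4-bis(methoxymethoxy)phenyl]methyl}-2-(4-bromopent-4-en-1-yl)-3,4-dimethylcyclohexan-1-one | C=C(Br)CCC[C@H]1[C@](C)(Cc2ccc(OCOC)cc2OCOC)[C@@H](C)CCC1=O
F2 | step 20 | 1-{[(1R,2R,6S)-2-(4-bromopent-4-en-1-yl)-1,6-dimethyl-3-methylidenecyclohexyl]methyl}-2,4-bis(methoxymethoxy)benzene | C=C(Br)CCC[C@H]1[C@](C)(Cc2ccc(OCOC)cc2OCOC)[C@@H](C)CCC1=C
F3 | step 18 | (3R,4S)-3-{[2,4-bis(methoxymethoxy)phenyl]methyl}-2-(1-hydroxypent-4-yn-1-yl)-3,4-dimethylcyclohexan-1-one (mixture at C2 and the carbinol carbon) | C#CCCC(O)C1[C@](C)(Cc2ccc(OCOC)cc2OCOC)[C@@H](C)CCC1=O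
F4 | step 18 | (3R,4S)-3-{[2,4-bis(methoxymethoxy)phenyl]methyl}-3,4-dimethyl-2-(pent-4-yn-1-ylidene)cyclohexan-1-one | C#CCCC=C1C(=O)CC[C@H](C)[C@@]1(C)Cc1ccc(OCOC)cc1OCOC
F5 | step 17 | 2,4-bis(methoxymethoxy)-1-[(phenylsulfonyl)methyl]benzene | O=S(=O)(Cc1ccc(OCOC)cc1OCOC)c1ccccc1
F6 | step 17 | (2S,3R,4S)-3-{[2,4-bis(methoxymethoxy)phenyl](phenylsulfonyl)methyl}-3,4-dimethyl-2-(pent-4-yn-1-yl)cyclohexan-1-one (mixture at the sulfonyl-bearing carbon) | C#CCCC[C@H]1[C@](C)(C(c2ccc(OCOC)cc2OCOC)S(=O)(=O)c2ccccc2)[C@@H](C)CCC1=O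
F7 | step 17 | 1-{[(1R,2R,6S)-1,6-dimethyl-3-methylidene-2-(pent-4-yn-1-yl)cyclohexyl](phenylsulfonyl)methyl}-2,4-bis(methoxymethoxy)benzene (mixture at the sulfonyl-bearing carbon) | C#CCCC[C@H]1[C@](C)(C(c2ccc(OCOC)cc2OCOC)S(=O)(=O)c2ccccc2)[C@@H](C)CCC1=C
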